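3 questions stand on this flask of J: has it stopped at 1.0 h, and how much G and how much Q does it then hold?

| flask | J | remark | time |
|---|---|---|---|
| ochre | 1.9 M | the very flask that is asked about, followed so far |  |
| flask | 1.9 M |  | 1.0 h |

ochre run (percent of the J charged)

| time / min | G / % | Q / % |
|---|---|---|
| 0.833 | 1.4 | 0.4 |
| 2.50 | 12.6 | 5.0 |
| 4.00 | 28.2 | 14.9 |
| 6.00 | 44.1 | 29.4 |
| 10.0 | 49.8 | 42.9 |
| 12.0 | 51.6 | 46.9 |

(readings scatter by 1 percentage point)

- J is a solid; its amount is given per volume of the solution
- at the start none of J is in solution
- what has only dissolved of J counts as not reacted
- the reaction counts as stopped when no species that holds the J changes by six tenths of a point or more over the second half of the time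

1. why nothing more happens at 1.0 h, or that something still does (for what has run out or reacted, a solid counts together with what of it has only dissolved) (all of J has reacted / it is still moving / forward and back rates have come level)
2. amount of G at 1.0 h, in percent of the J charged
3. amount of Q at 1.0 h, in percent of the J charged

We ask what the end must be, then how fast it comes. Call the open share the part of the charge not yet in G or Q. It reads 26.5% at 6.00 min and 7.30% at 10.0 min, which gives a halving time of the open share of 2.15 min. At 12.0 min the open share reads 1.50%. The time left to 1.0 h is far longer than that halving time: it holds 22.3 halvings, so we expect J to be used up. In the ochre readings, the last interval sent 0.690 of what closed into Q, a ratio that carries their scatter. Giving the last open share that same split, we commit to G 52.1% and Q 47.9%.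

Our weak link is that G and Q stay put once filled. Over that last interval of the ochre run, G still read 1.8 percentage points higher while Q read 4 points higher, so up to 12.0 min the readings show no loss of G, within their scatter of 1 point.

The forecast says all of J has reacted, with G 52.2% and Q 47.8%: “Once J is gone, Q formation stops, leaving G and Q frozen.”

The flask gives all of J has reacted, with G 50.9% and Q 49.1%.

    X ⇌ L (K = 7.20, k = 0.0250 s⁻¹)
    L → E (k = 0.00600 s⁻¹)
    E → Q (k = 0.0110 s⁻¹)
    L → Z (k = 0.00440 s⁻¹)
    Z → G (k = 0.140 s⁻¹)
    X → G (k = 0.00330 s⁻¹)
    J ⇌ X, rate k7*(cs7 - [X]) while solid is left; crystals form when [X] > cs7 (solubility = 1.10 M, k = 0.0100 s⁻¹)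

This flask already holds G 50.9% and Q 49.1% at 0.500 h, which is 8.37 of our halving times after the last reading. The same charge read at 4.0 h lies 106 halvings past that reading, and that flask holds G 50.9% and Q 49.1%.

(The runs were generated by integration with constants of no real substance; noise was put on by code.)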